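## The problem

The target is methyl 8β-acetoxy-3β-[(E)-3-methylpent-2-enoyloxy]eudesma-4,11(13)-dien-12-oate. Eudesmane numbering is used throughout: ring A is C1–C5 and C10, ring B is C5–C10, C14 sits on C10, C15 on C4, and the acrylate C11–C13 on C7. Rings A and B share the quaternary C10 and the trigonal C5 of a tetrasubstituted C4=C5 alkene, so the bicycle is an octalin with only one sp3 fusion atom. There are four stereocentres, C3 (S), C7 (R), C8 (R) and C10 (R), and all four substituents lie on the face of C14. C10 has no stereogenic neighbour when it is made and must come from a catalyst. An axial C14 can then direct C8 (1,3) and C3 (1,4), but only if the bicycle is rigid at that moment, and C7 follows C8 through whatever closes ring B. The C8 oxygen is axial, syn to C14 and cis to the acrylate, so the free hydroxy ester is one step from the cis-fused α-methylene lactone. The exo-methylene ester is a Michael acceptor, the C3 ester is allylic, and its β,β-disubstituted enoate deconjugates with base, so organolithium reagents, strong base and hot acid are excluded once these groups are present. The feature that opens the structure is that C10 and C5, from which the two arms of ring B leave (C9–C8 and C6–C7), are the β- and α-carbons of a ring A cyclohexenone with its carbonyl at C4. Conjugate methylation makes the quaternary centre, and the enolate so formed accepts the second arm.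

## Retrosynthesis

**C3–O acyl bond.** Target 29 is cut at the C3 ester into allylic alcohol 27 and (E)-3-methylpent-2-enoic acid 28. The enoate is the most easily isomerised group and should see no further chemistry. Carrying it through ring construction would expose an allylic ester to Lewis acids. The forward step is a carbodiimide esterification of a secondary allylic alcohol.

**C3–H bond.** Alcohol 27 is traced to enone 26. In the rigid 10-methyl-4-en-3-one the axial C14 sends hydride to the α face, the best precedented way to a 3β-allylic alcohol in this ring system. This is reliable only after ring B is closed. The forward reaction must reduce the enone carbonyl and leave the acrylate and acetate.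

**C4=C5 alkene and C3 oxygen.** Enone 26 is derived from the Δ3 alkene 22 through ketol 25 and diol 24, with epoxide 23 between. No skeletal bond is cut, but the ring closure rests on this decision. While C5 is sp3 with its hydrogen trans to C14, ring B can close only as a trans-fused chair. The C5 arm is then not attached to an alkene, so there is no β,γ-unsaturated aldehyde and no doubly allylic C6. The trisubstituted alkene is inert to everything done on the arms. Forming the 4-ene or the enone earlier was weighed and rejected for these reasons. The forward direction asks for α-face epoxidation, trans-diaxial hydrolysis, oxidation of the secondary alcohol and anti elimination of the axial tertiary hydroxyl toward H5.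

**C8–O acetyl and C7–C8.** Acetate 22 comes from alcohol 21, and ring B of 21 is opened at C7–C8 to aldehyde 19, whose C5 arm ends in a Z-2-(bromomethyl)acrylate. This cut removes the ring, both ring B stereocentres and the exo-methylene at once and gives the acrylate as the open methyl ester. Cuts at C6–C7 or C8–C9 would leave the acrylate or the oxygen to be added later. The precursor is a monocyclic cyclohexene with two stereocentres. The forward reaction, an intramolecular Barbier allylation with CrCl2, must react through C7, give the cis C7/C8 pair and choose the face syn to C14.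

**C7–C11 and the allylic bromide.** Aldehyde 19 is simplified through alcohol 18 and silyl ether 17 to the Morita–Baylis–Hillman adduct 16, which is cut at C7–C11 into aldehyde 14 and methyl acrylate 15. This brings in C11–C13 at the right oxidation level in one step. The bromide is then made with allylic transposition, which also fixes the Z geometry. Olefination routes would need a separate functionalisation of C13.

**C4–C15.** Aldehyde 14 comes from ester 12 by way of alcohol 13. Ester 12 is cut at C4–C15 to enol triflate 11, made from ketone 9 through its kinetic enolate 10. Cross-coupling at the triflate places the methyl group and the double bond without ambiguity, whereas methyl addition to the ketone and dehydration would give alkene mixtures. Triflation also removes the carbonyl next to C5, so this centre can no longer epimerise.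

**C10–C14 and C5–C6 (key disconnection).** Ketone 9 is cut at both bonds into enone 5, methylmagnesium bromide 6 and tert-butyl bromoacetate 7, joined through magnesium enolate 8. A stepwise sequence would need regioselective enolisation toward the hindered C5; the one-flask process uses the enolate where the conjugate addition leaves it. The precursor has no stereocentre. The forward reaction must set C10 by catalyst control and place the new arm trans to the existing one.

**Ring A.** Enone 5 is the silyl ether (from chloride 4) of hydroxy enone 3, which comes from 2-(3-methoxyphenyl)ethanol 1 by Birch reduction to diene 2 and acid hydrolysis.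

## Roads not taken

Alternative 1: The bond C7–C8 is cut in the complete 8-O-deacetyl target A1. This leaves the monocyclic aldehyde A2, in which ring A already has the C4=C5 alkene, the C3 ester and the Z-allylic bromide on the C5 arm. In the forward direction CrCl2 makes an allylchromium species whose γ-carbon C7 adds to the C8 aldehyde.
- Merits: ring B, C7, C8 and the exo-methylene arise in the last skeletal step, and only acetylation follows. The cis C7/C8 relation of such closures is well precedented.
- Weak points: with C5 trigonal the closing chair is reachable from two conformers of ring A, one with C14 and one with C1 axial on ring B. Each puts the metal-bound oxygen syn-axial to a carbon on C10, so the face relative to C10 is not secured. A2 has a doubly allylic C6 and is reached through β,γ-unsaturated carbonyl compounds that conjugate easily. An allylic ester must survive the Lewis-acidic metal. The plan does not say how C10 is made.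
- Comparison: the chosen route uses the same bond formation in step 12, so the two differ in timing. Alternative 1 is better in end-game economy, one step after ring closure against six. The chosen plan sets against this a closure on 19, where C5 is still sp3 and the trans fusion leaves one chair, and a catalytic origin for C10.

Alternative 2: The bond C7–C11 is cut. Lactol ether A3 is formed from the mixed bromoacetal A4 of an 8β-hydroxy-4,6-dien-3-one. Bu3SnH and AIBN generate the C11 radical, which adds 5-exo to C7, and the resulting dienyl radical is reduced to the 4-en-3-one.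
- Merits: the tether guarantees cis C7/C8, and on this single point the road is safer than the chosen Barbier step. C8 relays its configuration to C7, and radical conditions tolerate the enone.
- Weak points: A4 already needs C8 and C10 in the right relation, for which nothing is offered. After cyclisation the acetal must be oxidised to the lactone, the α-methylene introduced by enolate chemistry beside an enone, and the cis lactone opened to methyl ester and acetate against its tendency to re-close. A ring is built only to be undone. Hydrogen return to the dienyl radical may give the deconjugated 5-ene, and tin is used in stoichiometric amount.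
- Comparison: the chosen plan answers the cis guarantee with the single-chair argument in the trans-fused series and a corrective oxidation–reduction at C8. It also delivers the acrylate open and with its methylene in the ring-closing step.

Alternative 3: The bonds C1–C2 and C5–C10 are cut together. Heating lactone A6, which carries a silyloxy vinylallene on C7 and a methallyl group on C8, lets the diene C2–C5 add to the 1,1-disubstituted alkene. Rings A and B close and the quaternary centre forms in the tricyclic dienol ether A5, the allene axis setting C10.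
- Merits: two rings, two C–C bonds and C10 in one step, with ring A at the enone oxidation level. In bond-forming economy this road is clearly better than the chosen plan, which needs many steps from its key step to a comparable bicycle.
- Weak points: three stereo-elements of A6 (C7, C8 and the axis) must be made and matched before the key step. An unactivated 1,1-disubstituted dienophile needs high temperature, where vinylallenes undergo 1,5-hydrogen shifts. Protonation of the dienol ether must return the 4-en-3-one and not the 5-ene. The lactone problem of Alternative 2 returns.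
- Comparison: the chosen plan sets against this a quaternary centre made from an achiral enone by a catalytic step with close precedent, and no lactone to open.

Key step: step 3

Assumption: the chiral imidazolinium chloride (carbene precursor) is used as the enantiomer that sends methyl to the Si face of C10, and acid 28 is bought as the pure E isomer.

## Route

Step 1
Reactants: 1 2-(3-methoxyphenyl)ethanol
Product: 3 3-(2-hydroxyethyl)cyclohex-2-en-1-one, via methoxy diene 2 (not isolated)
Conditions: Li, NH3(l), t-BuOH, THF, −78 → −33 °C; NH4Cl; then 2 M HCl, THF, rt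
Reagents that add atoms: water, O
Why: Birch reduction of a 3-alkylanisole gives the 1-methoxycyclohexa-1,4-diene; acid hydrolysis of the enol ether and migration of the double bond into conjugation give the 3-substituted cyclohexenone.

Step 2
Reactants: 3 3-(2-hydroxyethyl)cyclohex-2-en-1-one; 4 tert-butyldimethylsilyl chloride
Product: 5 3-[2-(tert-butyldimethylsilyloxy)ethyl]cyclohex-2-en-1-one
Conditions: imidazole, DMF, rt
Reagents that add atoms: none
Why: Silylation of the primary alcohol; the silyl ether masks the C8 oxygen through the organometallic steps.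

Step 3
Reactants: 5 3-[2-(tert-butyldimethylsilyloxy)ethyl]cyclohex-2-en-1-one; 6 methylmagnesium bromide; 7 tert-butyl bromoacetate
Product: 9 tert-butyl 2-[(1R,2R)-2-[2-(tert-butyldimethylsilyloxy)ethyl]-2-methyl-6-oxocyclohexyl]acetate, via bromomagnesium enolate 8 (not isolated)
Conditions: Cu(OTf)2 (3 mol %), chiral imidazolinium chloride (4 mol %), 6, Et2O, 0 °C; then 7, DMPU, −30 °C → rt
Reagents that add atoms: none
Why: The Grignard reagent deprotonates the imidazolinium salt and converts Cu(OTf)2 into a carbene-bound monovalent methylcopper species, which forms a π-complex with enone 5, adds at C10 to give a trivalent copper enolate and forms C10–C14 by reductive elimination, leaving bromomagnesium enolate 8 with its double bond fixed between C4 and C5. DMPU and 7 then let this enolate displace bromide by SN2 and form C5–C6, so ring A with the C9–C8 arm, the methyl C14 and the C6–C7 arm are joined in one flask. The closest known reaction type is the copper–carbene-catalysed asymmetric conjugate addition of Grignard reagents to 3-substituted cyclohex-2-enones with trapping of the magnesium enolate by a reactive alkyl halide. No ring closes. C10 is set by the ligand alone, since 5 has no stereocentre: methyl delivery to the Si face of the β-carbon gives 10R. C5 is set by the substrate: the bromoacetate approaches the enolate face opposite the larger silyloxyethyl arm, which places C6 cis to C14 (5R) and the two arms trans, as ring B closure will need. The step needs 1,4- over 1,2-addition (secured by copper) and C-monoalkylation at C5 (secured by the regiodefined enolate, the reactive α-halo ester and the tert-butyl ester, which resists attack at its carbonyl).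

Step 4
Reactants: 9 tert-butyl 2-[(1R,2R)-2-[2-(tert-butyldimethylsilyloxy)ethyl]-2-methyl-6-oxocyclohexyl]acetate
Product: 11 tert-butyl 2-[(1R,6R)-6-[2-(tert-butyldimethylsilyloxy)ethyl]-6-methyl-2-(trifluoromethanesulfonyloxy)cyclohex-2-en-1-yl]acetate, via potassium enolate 10 (not isolated)
Conditions: KN(SiMe3)2, THF, −78 °C; PhNTf2, −78 → 0 °C
Reagents that add atoms: N-phenylbis(trifluoromethanesulfonimide), O=S(=O)(N(c1ccccc1)S(=O)(=O)C(F)(F)F)C(F)(F)F
Why: Kinetic deprotonation occurs at the unhindered C3 methylene and not at the tertiary C5 beside the quaternary centre; O-triflation of enolate 10 fixes the C3=C4 double bond and removes the carbonyl that kept C5 epimerisable.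

Step 5
Reactants: 11 tert-butyl 2-[(1R,6R)-6-[2-(tert-butyldimethylsilyloxy)ethyl]-6-methyl-2-(trifluoromethanesulfonyloxy)cyclohex-2-en-1-yl]acetate; 6 methylmagnesium bromide
Product: 12 tert-butyl 2-[(1R,6R)-6-[2-(tert-butyldimethylsilyloxy)ethyl]-2,6-dimethylcyclohex-2-en-1-yl]acetate
Conditions: Fe(acac)3 (5 mol %), THF/NMP, −30 °C
Reagents that add atoms: none
Why: Iron-catalysed Kumada-type cross-coupling of an alkenyl triflate with a methyl Grignard reagent; it is fast at low temperature, so the tert-butyl ester is untouched, and it installs C15 with the alkene position defined.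

Step 6
Reactants: 12 tert-butyl 2-[(1R,6R)-6-[2-(tert-butyldimethylsilyloxy)ethyl]-2,6-dimethylcyclohex-2-en-1-yl]acetate
Product: 13 2-[(1R,6R)-6-[2-(tert-butyldimethylsilyloxy)ethyl]-2,6-dimethylcyclohex-2-en-1-yl]ethanol
Conditions: LiAlH4, Et2O, 0 °C
Reagents that add atoms: none
Why: Hydride reduction of the ester to the primary alcohol; the silyl ether and the trisubstituted alkene are inert.

Step 7
Reactants: 13 2-[(1R,6R)-6-[2-(tert-butyldimethylsilyloxy)ethyl]-2,6-dimethylcyclohex-2-en-1-yl]ethanol
Product: 14 2-[(1R,6R)-6-[2-(tert-butyldimethylsilyloxy)ethyl]-2,6-dimethylcyclohex-2-en-1-yl]acetaldehyde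
Conditions: Dess–Martin periodinane, NaHCO3, CH2Cl2, 0 °C → rt
Reagents that add atoms: none
Why: Dess–Martin oxidation under buffered conditions; the aldehyde is γ,δ-unsaturated, so it cannot move into conjugation.

Step 8
Reactants: 14 2-[(1R,6R)-6-[2-(tert-butyldimethylsilyloxy)ethyl]-2,6-dimethylcyclohex-2-en-1-yl]acetaldehyde; 15 methyl acrylate
Product: 16 methyl 3-hydroxy-2-methylidene-4-[(1R,6R)-6-[2-(tert-butyldimethylsilyloxy)ethyl]-2,6-dimethylcyclohex-2-en-1-yl]butanoate (both epimers at the carbinol carbon C7)
Conditions: 15 (excess), DABCO, 1,4-dioxane/H2O (1:1), rt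
Reagents that add atoms: none
Why: Morita–Baylis–Hillman reaction: DABCO adds to the acrylate and the resulting enolate attacks the aldehyde, forming C7–C11. The new carbinol centre is removed in the next step, so its configuration does not matter.

Step 9
Reactants: 16 methyl 3-hydroxy-2-methylidene-4-[(1R,6R)-6-[2-(tert-butyldimethylsilyloxy)ethyl]-2,6-dimethylcyclohex-2-en-1-yl]butanoate
Product: 17 methyl (2Z)-2-(bromomethyl)-4-[(1R,6R)-6-[2-(tert-butyldimethylsilyloxy)ethyl]-2,6-dimethylcyclohex-2-en-1-yl]but-2-enoate
Conditions: NBS, Me2S, CH2Cl2, 0 °C → rt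
Reagents that add atoms: N-bromosuccinimide, O=C1CCC(=O)N1Br
Why: The alkoxysulfonium salt formed with the bromodimethylsulfonium reagent (Corey–Kim type) is displaced by bromide with allylic transposition (SN2′). This gives the more stable Z alkene, with C6 cis to the bromomethyl group.

Step 10
Reactants: 17 methyl (2Z)-2-(bromomethyl)-4-[(1R,6R)-6-[2-(tert-butyldimethylsilyloxy)ethyl]-2,6-dimethylcyclohex-2-en-1-yl]but-2-enoate
Product: 18 methyl (2Z)-2-(bromomethyl)-4-[(1R,6R)-6-(2-hydroxyethyl)-2,6-dimethylcyclohex-2-en-1-yl]but-2-enoate
Conditions: HF (48 % aq.), MeCN, 0 °C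
Reagents that add atoms: none
Why: Acidic fluoride cleaves the primary silyl ether; amine-containing fluoride sources are avoided because they would attack the allylic bromide.

Step 11
Reactants: 18 methyl (2Z)-2-(bromomethyl)-4-[(1R,6R)-6-(2-hydroxyethyl)-2,6-dimethylcyclohex-2-en-1-yl]but-2-enoate
Product: 19 methyl (2Z)-2-(bromomethyl)-4-[(1R,6R)-2,6-dimethyl-6-(2-oxoethyl)cyclohex-2-en-1-yl]but-2-enoate
Conditions: Dess–Martin periodinane, NaHCO3, CH2Cl2, 0 °C → rt
Reagents that add atoms: none
Why: Dess–Martin oxidation tolerates the allylic bromide and the acrylate; the aldehyde hangs on the quaternary C10 through C9 and has no epimerisable centre.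

Step 12
Reactants: 19 methyl (2Z)-2-(bromomethyl)-4-[(1R,6R)-2,6-dimethyl-6-(2-oxoethyl)cyclohex-2-en-1-yl]but-2-enoate
Product: 21 methyl (5R,7R,8R,10R)-8-hydroxyeudesma-3,11(13)-dien-12-oate (5α-H; 8β-OH), via allylchromium dichloride 20 (not isolated)
Conditions: CrCl2 (5 equiv), THF, rt, slow addition of 19 (0.005 M); pH 7 buffer work-up
Reagents that add atoms: none
Why: Intramolecular Barbier allylation of the Nozaki–Hiyama type: two equivalents of divalent chromium turn the bromide into allylchromium 20, whose γ-carbon C7 adds to the C8 aldehyde (6-exo-trig) through a closed chair transition state fused to the forming chair of ring B. Allylic strain in the Z-allyl unit keeps C11 equatorial on ring B, which puts the metal-bound oxygen axial (cis). Because C5 locks a trans ring fusion, only the 7β,8β arrangement (7R,8R) fits this transition state; neutral work-up keeps the hydroxy ester open.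

Step 13
Reactants: 21 methyl (5R,7R,8R,10R)-8-hydroxyeudesma-3,11(13)-dien-12-oate
Product: 22 methyl (5R,7R,8R,10R)-8-acetoxyeudesma-3,11(13)-dien-12-oate
Conditions: Ac2O, Et3N, DMAP, CH2Cl2, 0 °C (on crude 21)
Reagents that add atoms: acetic anhydride, CC(=O)OC(C)=O
Why: DMAP-catalysed acetylation of the axial secondary alcohol, done at once so that acylation outruns lactonisation onto the cis ester.

Step 14
Reactants: 22 methyl (5R,7R,8R,10R)-8-acetoxyeudesma-3,11(13)-dien-12-oate
Product: 24 methyl (3R,4R,5R,7R,8R,10R)-8-acetoxy-3,4-dihydroxyeudesm-11(13)-en-12-oate (3α-OH; 4β-OH), via 3α,4α-epoxide 23 (not isolated)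
Conditions: mCPBA, NaHCO3, CH2Cl2, 0 °C; then HClO4 (cat.), THF/H2O, rt
Reagents that add atoms: 3-chloroperoxybenzoic acid, OOC(=O)c1cccc(Cl)c1; water, O
Why: Prilezhaev epoxidation selects the electron-rich C3=C4 alkene over the acrylate and occurs on the α face, away from the axial C14. Aqueous acid opens epoxide 23 trans-diaxially at the tertiary C4 from the β side, leaving the C4 hydroxyl axial.

Step 15
Reactants: 24 methyl (3R,4R,5R,7R,8R,10R)-8-acetoxy-3,4-dihydroxyeudesm-11(13)-en-12-oate
Product: 25 methyl (4R,5R,7R,8R,10R)-8-acetoxy-4-hydroxy-3-oxoeudesm-11(13)-en-12-oate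
Conditions: IBX, DMSO, rt
Reagents that add atoms: none
Why: IBX oxidises the secondary alcohol of a 1,2-diol to the ketone without glycol cleavage; the tertiary alcohol cannot react.

Step 16
Reactants: 25 methyl (4R,5R,7R,8R,10R)-8-acetoxy-4-hydroxy-3-oxoeudesm-11(13)-en-12-oate
Product: 26 methyl (7R,8R,10R)-8-acetoxy-3-oxoeudesma-4,11(13)-dien-12-oate
Conditions: SOCl2, pyridine, CH2Cl2, −10 → 0 °C
Reagents that add atoms: none
Why: E2 dehydration of the chlorosulfite: the axial 4β oxygen is anti-periplanar to the axial H5α, so elimination runs into the ring and gives the conjugated tetrasubstituted C4=C5 alkene. C3 carries no hydrogen to compete, and the relay centre C5 is erased.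

Step 17
Reactants: 26 methyl (7R,8R,10R)-8-acetoxy-3-oxoeudesma-4,11(13)-dien-12-oate
Product: 27 methyl (3S,7R,8R,10R)-8-acetoxy-3-hydroxyeudesma-4,11(13)-dien-12-oate
Conditions: NaBH4, CeCl3·7H2O, MeOH, −78 → −40 °C
Reagents that add atoms: none
Why: Luche reduction: 1,2-hydride delivery to the α face, anti to the axial C14 of the now rigid octalin, gives the pseudo-equatorial 3β alcohol (3S). The hard cerium-modified borohydride at low temperature spares the acrylate and the acetate.

Step 18
Reactants: 27 methyl (3S,7R,8R,10R)-8-acetoxy-3-hydroxyeudesma-4,11(13)-dien-12-oate; 28 (E)-3-methylpent-2-enoic acid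
Product: 29 methyl (3S,7R,8R,10R)-8-acetoxy-3-[(2E)-3-methylpent-2-enoyloxy]eudesma-4,11(13)-dien-12-oate (CNP0118541.1)
Conditions: DCC, DMAP (cat.), CH2Cl2, 0 °C → rt
Reagents that add atoms: none
Why: Steglich esterification of the secondary allylic alcohol; neutral carbodiimide activation avoids ionisation at C3 and keeps the E enoate in conjugation.

## Compound list

1 | 2-(3-methoxyphenyl)ethanol | COc1cccc(CCO)c1 | starting material
2 | 2-(5-methoxycyclohexa-1,4-dien-1-yl)ethanol | COC1=CCC(CCO)=CC1 | intermediate (not isolated)
3 | 3-(2-hydroxyethyl)cyclohex-2-en-1-one | O=C1C=C(CCO)CCC1 | intermediate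
4 | tert-butyldimethylsilyl chloride | CC(C)(C)[Si](C)(C)Cl | starting material
5 | 3-[2-(tert-butyldimethylsilyloxy)ethyl]cyclohex-2-en-1-one | O=C1C=C(CCO[Si](C)(C)C(C)(C)C)CCC1 | intermediate
6 | methylmagnesium bromide | C[Mg]Br | starting material
7 | tert-butyl bromoacetate | CC(C)(C)OC(=O)CBr | starting material
8 | bromomagnesium (3R)-3-[2-(tert-butyldimethylsilyloxy)ethyl]-3-methylcyclohex-1-en-1-olate | C[C@]1(CCO[Si](C)(C)C(C)(C)C)CCCC(O[Mg]Br)=C1 | intermediate (not isolated)
9 | tert-butyl 2-[(1R,2R)-2-[2-(tert-butyldimethylsilyloxy)ethyl]-2-methyl-6-oxocyclohexyl]acetate | O=C1CCC[C@](C)(CCO[Si](C)(C)C(C)(C)C)[C@H]1CC(=O)OC(C)(C)C | intermediate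
10 | potassium (5R,6R)-6-(2-tert-butoxy-2-oxoethyl)-5-[2-(tert-butyldimethylsilyloxy)ethyl]-5-methylcyclohex-1-en-1-olate | [K+].[O-]C1=CCC[C@](C)(CCO[Si](C)(C)C(C)(C)C)[C@H]1CC(=O)OC(C)(C)C | intermediate (not isolated)
11 | tert-butyl 2-[(1R,6R)-6-[2-(tert-butyldimethylsilyloxy)ethyl]-6-methyl-2-(trifluoromethanesulfonyloxy)cyclohex-2-en-1-yl]acetate | O=S(=O)(OC1=CCC[C@](C)(CCO[Si](C)(C)C(C)(C)C)[C@H]1CC(=O)OC(C)(C)C)C(F)(F)F | intermediate
12 | tert-butyl 2-[(1R,6R)-6-[2-(tert-butyldimethylsilyloxy)ethyl]-2,6-dimethylcyclohex-2-en-1-yl]acetate | CC1=CCC[C@](C)(CCO[Si](C)(C)C(C)(C)C)[C@H]1CC(=O)OC(C)(C)C | intermediate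
13 | 2-[(1R,6R)-6-[2-(tert-butyldimethylsilyloxy)ethyl]-2,6-dimethylcyclohex-2-en-1-yl]ethanol | CC1=CCC[C@](C)(CCO[Si](C)(C)C(C)(C)C)[C@H]1CCO | intermediate
14 | 2-[(1R,6R)-6-[2-(tert-butyldimethylsilyloxy)ethyl]-2,6-dimethylcyclohex-2-en-1-yl]acetaldehyde | CC1=CCC[C@](C)(CCO[Si](C)(C)C(C)(C)C)[C@H]1CC=O | intermediate
15 | methyl acrylate | C=CC(=O)OC | starting material
16 | methyl 3-hydroxy-2-methylidene-4-[(1R,6R)-6-[2-(tert-butyldimethylsilyloxy)ethyl]-2,6-dimethylcyclohex-2-en-1-yl]butanoate (both epimers at the carbinol carbon, left open in the string) | CC1=CCC[C@](C)(CCO[Si](C)(C)C(C)(C)C)[C@H]1CC(O)C(=C)C(=O)OC | intermediate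
17 | methyl (2Z)-2-(bromomethyl)-4-[(1R,6R)-6-[2-(tert-butyldimethylsilyloxy)ethyl]-2,6-dimethylcyclohex-2-en-1-yl]but-2-enoate | CC1=CCC[C@](C)(CCO[Si](C)(C)C(C)(C)C)[C@H]1C/C=C(\CBr)C(=O)OC | intermediate
18 | methyl (2Z)-2-(bromomethyl)-4-[(1R,6R)-6-(2-hydroxyethyl)-2,6-dimethylcyclohex-2-en-1-yl]but-2-enoate | CC1=CCC[C@](C)(CCO)[C@H]1C/C=C(\CBr)C(=O)OC | intermediate
19 | methyl (2Z)-2-(bromomethyl)-4-[(1R,6R)-2,6-dimethyl-6-(2-oxoethyl)cyclohex-2-en-1-yl]but-2-enoate | CC1=CCC[C@](C)(CC=O)[C@H]1C/C=C(\CBr)C(=O)OC | intermediate
20 | allylchromium dichloride derived from 19 (chromium on C13) | CC1=CCC[C@](C)(CC=O)[C@H]1C/C=C(\C[Cr](Cl)Cl)C(=O)OC | intermediate (not isolated)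
21 | methyl (5R,7R,8R,10R)-8-hydroxyeudesma-3,11(13)-dien-12-oate (5α-H, 8β-OH) | C=C(C(=O)OC)[C@H]1C[C@H]2C(C)=CCC[C@]2(C)C[C@H]1O | intermediate
22 | methyl (5R,7R,8R,10R)-8-acetoxyeudesma-3,11(13)-dien-12-oate | C=C(C(=O)OC)[C@H]1C[C@H]2C(C)=CCC[C@]2(C)C[C@H]1OC(C)=O | intermediate
23 | methyl (3R,4S,5R,7R,8R,10R)-8-acetoxy-3,4-epoxyeudesm-11(13)-en-12-oate (3α,4α-epoxide) | C=C(C(=O)OC)[C@H]1C[C@H]2[C@]3(C)O[C@@H]3CC[C@]2(C)C[C@H]1OC(C)=O | intermediate (not isolated)
24 | methyl (3R,4R,5R,7R,8R,10R)-8-acetoxy-3,4-dihydroxyeudesm-11(13)-en-12-oate (3α-OH, 4β-OH) | C=C(C(=O)OC)[C@H]1C[C@H]2[C@@](C)(O)[C@H](O)CC[C@]2(C)C[C@H]1OC(C)=O | intermediate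
25 | methyl (4R,5R,7R,8R,10R)-8-acetoxy-4-hydroxy-3-oxoeudesm-11(13)-en-12-oate (4β-OH) | C=C(C(=O)OC)[C@H]1C[C@H]2[C@@](C)(O)C(=O)CC[C@]2(C)C[C@H]1OC(C)=O | intermediate
26 | methyl (7R,8R,10R)-8-acetoxy-3-oxoeudesma-4,11(13)-dien-12-oate | C=C(C(=O)OC)[C@H]1CC2=C(C)C(=O)CC[C@]2(C)C[C@H]1OC(C)=O | intermediate
27 | methyl (3S,7R,8R,10R)-8-acetoxy-3-hydroxyeudesma-4,11(13)-dien-12-oate | C=C(C(=O)OC)[C@H]1CC2=C(C)[C@@H](O)CC[C@]2(C)C[C@H]1OC(C)=O | intermediate
28 | (E)-3-methylpent-2-enoic acid | CC/C(C)=C/C(=O)O | starting material
29 | methyl (3S,7R,8R,10R)-8-acetoxy-3-[(2E)-3-methylpent-2-enoyloxy]eudesma-4,11(13)-dien-12-oate | C=C(C(=O)OC)[C@H]1CC2=C(C)[C@@H](OC(=O)/C=C(\C)CC)CC[C@]2(C)C[C@H]1OC(C)=O | target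

## Step count

Total: 18 steps. Longest linear sequence: 18 steps, from 1 to 29.

## Least certain steps

**Step 3 (key step).** Enantiofacial control may be incomplete with the small methyl Grignard reagent. The aggregated magnesium enolate may also alkylate slowly, so proton transfer can move the enolate and erode the trans placement at C5 on which ring B closure now depends. Epimers at C5 would be separated at 9; the minor one can be re-equilibrated with base while the C4 carbonyl is present.
Fallback, from 5 back to 9: the two bonds are made in two operations. Me3Al with copper thiophene-2-carboxylate and a chiral phosphoramidite ligand adds methyl to 5. The aluminium enolate is trapped with TMSOTf as the trimethylsilyl enol ether F1. MeLi in THF then releases the lithium enolate regiospecifically, and this is alkylated with 7 in the presence of DMPU to give 9.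

**Step 12.** The closed chair places the chromium-bound oxygen syn-axial to C14. Isomerisation of the allylchromium species to its E form or an open transition state could therefore deliver the equatorial 8α alcohol. The cis hydroxy ester may also lactonise on work-up.
Fallback, from 21 (as a mixture at C8) back to 21: Dess–Martin oxidation gives the 8-ketone F2. NaBH4 with CeCl3·7H2O at −78 °C then delivers hydride from the α face, the β face being blocked by the axial C14, and returns the 8β alcohol 21, which is acetylated at once.

**Step 14.** Under aqueous acid the epoxide may lose a proton or undergo a hydride shift instead of capturing water at the hindered β face of C4.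
Fallback, from 22 back to 26: catalytic OsO4 with N-methylmorpholine N-oxide dihydroxylates the trisubstituted alkene from the α face to the 3α,4α-diol F3. IBX gives the 4α-hydroxy-3-ketone F4. The Burgess reagent then removes the tertiary hydroxyl by syn elimination with the cis H5α to give enone 26.

**Step 16.** Elimination may be slow because the tertiary carbinol is next to a carbonyl, letting chloride substitution or loss of a C15 hydrogen (exocyclic alkene) compete.
Fallback, from 24 back to 26: the dehydration is moved to a substrate without the ketone. Diol 24 is silylated at the secondary hydroxyl (Et3SiCl, imidazole) to the 3α-triethylsilyl ether F5. SOCl2 in pyridine eliminates the axial 4β hydroxyl toward H5α to the 3α-silyloxy-4-ene F6. HF·pyridine frees the 3α-hydroxy-4-ene F7, and Dess–Martin oxidation gives enone 26.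

**Step 8.** The amine-catalysed addition may be sluggish with this β-branched aldehyde, leaving time for self-aldol condensation.
Fallback, from 14 back to 16: a preformed nucleophile is used. Hydroalumination of methyl propiolate with i-Bu2AlH and N-methylmorpholine N-oxide gives the α-aluminoacrylate, which adds to 14 at 0 °C to give 16 directly. No new compound is formed.

## Further compounds

F1 | step 3 | tert-butyldimethyl{2-[(1R)-1-methyl-3-(trimethylsilyloxy)cyclohex-2-en-1-yl]ethoxy}silane | C[C@]1(CCO[Si](C)(C)C(C)(C)C)CCCC(O[Si](C)(C)C)=C1
F2 | step 12 | methyl (5R,7R,10R)-8-oxoeudesma-3,11(13)-dien-12-oate | C=C(C(=O)OC)[C@H]1C[C@H]2C(C)=CCC[C@]2(C)CC1=O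
F3 | step 14 | methyl (3R,4S,5R,7R,8R,10R)-8-acetoxy-3,4-dihydroxyeudesm-11(13)-en-12-oate (3α-OH, 4α-OH) | C=C(C(=O)OC)[C@H]1C[C@H]2[C@](C)(O)[C@H](O)CC[C@]2(C)C[C@H]1OC(C)=O
F4 | step 14 | methyl (4S,5R,7R,8R,10R)-8-acetoxy-4-hydroxy-3-oxoeudesm-11(13)-en-12-oate (4α-OH) | C=C(C(=O)OC)[C@H]1C[C@H]2[C@](C)(O)C(=O)CC[C@]2(C)C[C@H]1OC(C)=O
F5 | step 16 | methyl (3R,4R,5R,7R,8R,10R)-8-acetoxy-4-hydroxy-3-(triethylsilyloxy)eudesm-11(13)-en-12-oate | C=C(C(=O)OC)[C@H]1C[C@H]2[C@@](C)(O)[C@H](O[Si](CC)(CC)CC)CC[C@]2(C)C[C@H]1OC(C)=O
F6 | step 16 | methyl (3R,7R,8R,10R)-8-acetoxy-3-(triethylsilyloxy)eudesma-4,11(13)-dien-12-oate | C=C(C(=O)OC)[C@H]1CC2=C(C)[C@H](O[Si](CC)(CC)CC)CC[C@]2(C)C[C@H]1OC(C)=O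
F7 | step 16 | methyl (3R,7R,8R,10R)-8-acetoxy-3-hydroxyeudesma-4,11(13)-dien-12-oate | C=C(C(=O)OC)[C@H]1CC2=C(C)[C@H](O)CC[C@]2(C)C[C@H]1OC(C)=O
F0 | step 8 | none | none
A1 | alternative 1 | methyl (3S,7R,8R,10R)-8-hydroxy-3-[(2E)-3-methylpent-2-enoyloxy]eudesma-4,11(13)-dien-12-oate | C=C(C(=O)OC)[C@H]1CC2=C(C)[C@@H](OC(=O)/C=C(\C)CC)CC[C@]2(C)C[C@H]1O
A2 | alternative 1 | methyl (2Z)-2-(bromomethyl)-4-[(3S,6R)-2,6-dimethyl-3-[(2E)-3-methylpent-2-enoyloxy]-6-(2-oxoethyl)cyclohex-1-en-1-yl]but-2-enoate | COC(=O)C(/CBr)=C/CC1=C(C)[C@@H](OC(=O)/C=C(\C)CC)CC[C@]1(C)CC=O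
A3 | alternative 2 | (7R,8R,10R)-12-ethoxy-8,12-epoxy-13-noreudesm-4-en-3-one (cis-fused ethoxy lactol ether) | CCOC1C[C@H]2CC3=C(C)C(=O)CC[C@]3(C)C[C@H]2O1
A4 | alternative 2 | (8R,10R)-8-(2-bromo-1-ethoxyethoxy)-11,12,13-trinoreudesma-4,6-dien-3-one | CCOC(CBr)O[C@@H]1C[C@@]2(C)CCC(=O)C(C)=C2C=C1
A5 | alternative 3 | (7S,8R,10R)-3-(tert-butyldimethylsilyloxy)-13-noreudesma-3,5-dien-8,12-olide | O=C1C[C@H]2C=C3C(C)=C(O[Si](C)(C)C(C)(C)C)CC[C@]3(C)C[C@H]2O1
A6 | alternative 3 | (4S,5R)-4-[4-(tert-butyldimethylsilyloxy)-3-methylpenta-1,2,4-trien-1-yl]-5-(2-methylprop-2-en-1-yl)oxolan-2-one (allene axis as required for 10R, not encoded in the string) | C=C(O[Si](C)(C)C(C)(C)C)C(C)=C=C[C@@H]1CC(=O)O[C@@H]1CC(C)=C
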